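**Retrosynthetic overview**
1. Target 23 ← alcohol 22 ← silyl ether quinone 21 ← hydroquinone 20; the last three operations are Ag2O oxidation, desilylation and acylation.
2. The strategy rests on ring B, the benzoquinone ring: oxygens on C1 and C4 and a single carbon substituent (C2 of furan ring A) on C2 beside C1. This maps onto 3-furyl-4-hydroxy-4-vinylcyclobutenone 17, whose four ring carbons and two oxygens plus the two vinyl carbons become ring B.
3. 17 ← vinylmagnesium bromide 16 + furylcyclobutenedione 15 ← diisopropyl squarate 10 + furyllithium 11, then hydride and acid.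
4. 11 ← 2-stannylfuran 9 ← cross-metathesis and silylation ← homoallylic alcohol 7 (allylboration sets the only stereocentre) ← 5-stannyl-3-furaldehyde 5 ← furan-3-carbaldehyde 1.
5. Ring order: furan ring A is bought, the four-membered ring comes from 10, and ring B is formed last, in step 8.

Key step: step 8

Assumption: the centre written [C@@H] is read as R (O > furan-3-yl > CH2 > H); the ring carbinol centres of 12, 13 and 17 are carried as mixtures because each becomes sp2 by the end of step 8.

Abbreviation used in names: Fu = 4-[(R)-4-methyl-1-(triisopropylsilyloxy)pent-3-en-1-yl]furan-2-yl (attached through furan C2, side chain on C4).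

**Step 1**
Reactants: 1 furan-3-carbaldehyde
Product: 5 tributyl(4-formylfuran-2-yl)stannane [5-(tributylstannyl)furan-3-carbaldehyde], via lithium morpholino alkoxide 2 (not isolated), via C5-lithiated alkoxide 3 (not isolated), via C5-stannylated alkoxide 4 (not isolated)
Conditions: morpholine, n-BuLi, THF, −78 °C; add 1; sec-BuLi, −78 °C; Bu3SnCl, −78 °C → rt; H2O
Reagents that add atoms: tributyltin chloride, CCCC[Sn](Cl)(CCCC)CCCC
Why: Lithium morpholide adds to the aldehyde to give a bulky, weakly coordinating α-amino alkoxide that shields C2, so sec-BuLi should remove the other α-proton (C5) and the tin chloride should trap that furyllithium (α-amino alkoxide-directed lithiation of a 3-furaldehyde, the aldehyde returning on aqueous work-up).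

**Step 2**
Reactants: 5 tributyl(4-formylfuran-2-yl)stannane
Product: 7 (R)-1-[5-(tributylstannyl)furan-3-yl]but-3-en-1-ol, via borinate ester 6 (not isolated)
Conditions: (+)-Ipc2B(allyl) [from (−)-α-pinene], Et2O, −78 °C; then HOCH2CH2NH2, rt
Reagents that add atoms: (+)-B-allyldiisopinocampheylborane, C=CCB([C@H]1C[C@H]2C[C@@H]([C@@H]1C)C2(C)C)[C@H]1C[C@H]2C[C@@H]([C@@H]1C)C2(C)C
Why: Brown allylboration through a closed chair transition state, in which the (−)-α-pinene-derived isopinocampheyl groups should steer allyl to the Re face of the aryl aldehyde and so set the carbinol centre as R by reagent control; the ethanolamine work-up uses no oxidant and should leave the C–Sn bond alone.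

**Step 3**
Reactants: 7 (R)-1-[5-(tributylstannyl)furan-3-yl]but-3-en-1-ol
Product: 8 tributyl{4-[(R)-1-(triisopropylsilyloxy)but-3-en-1-yl]furan-2-yl}stannane
Conditions: TIPSOTf, 2,6-lutidine, CH2Cl2, −78 → 0 °C
Reagents that add atoms: triisopropylsilyl trifluoromethanesulfonate, CC(C)[Si](OS(=O)(=O)C(F)(F)F)(C(C)C)C(C)C
Why: Silylation of a secondary alcohol with a silyl triflate and a hindered base, where excess lutidine should prevent protodestannylation and the bulky silyl ether is chosen to survive organolithium, hydride, dilute acid and heat.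

**Step 4**
Reactants: 8 tributyl{4-[(R)-1-(triisopropylsilyloxy)but-3-en-1-yl]furan-2-yl}stannane
Product: 9 tributyl(Fu)stannane
Conditions: 2-methylbut-2-ene (large excess), second-generation Grubbs catalyst (H2IMes)(PCy3)Cl2Ru=CHPh (cat.), CH2Cl2, 40 °C
Reagents that add atoms: 2-methylbut-2-ene, CC=C(C)C
Why: Olefin cross-metathesis of a terminal alkene with excess trisubstituted alkene should exchange =CH2 for =C(CH3)2 with loss of propene, without touching the stereocentre, the furan or the aryl–tin bond.

**Step 5**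
Reactants: 9 tributyl(Fu)stannane; 10 diisopropyl squarate
Product: 12 4-hydroxy-2,3-diisopropoxy-4-(Fu)cyclobut-2-en-1-one (both C4 epimers), via furyllithium 11 (not isolated)
Conditions: n-BuLi (1.0 equiv), THF, −78 °C; cannula into 10, THF, −78 °C; aq. NH4Cl
Reagents that add atoms: none
Why: Tin–lithium exchange should place lithium exactly on the carbon that carried tin, which fixes the site that direct deprotonation of a 3-substituted furan would not guarantee, and inverse 1,2-addition to one squarate carbonyl should stop at the mono-adduct because the resulting alkoxide deactivates the remaining vinylogous ester carbonyl.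

**Step 6**
Reactants: 12 4-hydroxy-2,3-diisopropoxy-4-(Fu)cyclobut-2-en-1-one
Product: 15 3-(Fu)cyclobut-3-ene-1,2-dione, via cyclobutene-1,4-diol 13 (not isolated), via hydroxy isopropoxy cyclobutenone 14 (not isolated)
Conditions: LiAlH(OtBu)3 (2.5 equiv), THF, −78 → 0 °C; then 2 M aq. HCl, 0 °C → rt (short, monitored)
Reagents that add atoms: water, O
Why: The hindered hydride should add 1,2 to the remaining carbonyl, and acid should then ionise the tertiary and afterwards the secondary allylic hydroxyl to isopropoxy-stabilised cyclobutenyl cations that hydrolyse to carbonyls with double-bond transposition (squarate-adduct to cyclobutenedione rearrangement), leaving hydrogen on the ring carbon that received the hydride; the secondary silyl ether and the trisubstituted alkene should tolerate brief cold dilute acid.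

**Step 7**
Reactants: 15 3-(Fu)cyclobut-3-ene-1,2-dione; 16 vinylmagnesium bromide
Product: 17 4-hydroxy-3-(Fu)-4-vinylcyclobut-2-en-1-one (both C4 epimers)
Conditions: 16 (1.1 equiv, slow addition), THF, −78 °C; aq. NH4Cl at −78 °C
Reagents that add atoms: none
Why: Cold 1,2-addition of the Grignard reagent should favour the carbonyl next to the furyl-bearing carbon, since the other carbonyl is a less electrophilic vinylogous furyl ketone; addition at the other carbonyl would lead to the same hydroquinone, and the new carbinol centre is destroyed in step 8.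

**Step 8**
Reactants: 17 4-hydroxy-3-(Fu)-4-vinylcyclobut-2-en-1-one
Product: 20 2-(Fu)benzene-1,4-diol, via dienylketene 18 (not isolated), via cyclohexadienone 19 (not isolated)
Conditions: degassed p-xylene, 138 °C, argon
Reagents that add atoms: none
Why: Heating should break the C1–C4 σ bond of 17 in a conrotatory 4π electrocyclic opening to dienylketene 18, in which the ketene carbon and the vinyl group lie cis across the new C3=C4 bond. The ketene C=C, the C3=C4 bond and the vinyl C=C should then undergo a thermal disrotatory 6π electrocyclisation that joins ketene C1 to the vinyl CH2 and closes the six-membered carbocycle (the only ring formed), and enolisation of dienone 19 should give the aromatic hydroquinone 20. The closest known reaction type is the thermal ring expansion of 4-alkenyl-4-hydroxycyclobutenones to hydroquinones (Moore rearrangement). No stereocentre is created, and because the C4 carbinol carbon becomes sp2 both epimers of 17 converge. The selectivity needed is torquoselectivity (hydroxyl outward, vinyl inward), which is secured by the donor hydroxyl on C4 since a donor on the sp3 carbon of a cyclobutene prefers outward rotation. The furan sits on sp2 C3 and cannot join a six-electron closure with the ketene, and the silyl ether keeps the side-chain oxygen from adding to the ketene.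

**Step 9**
Reactants: 20 2-(Fu)benzene-1,4-diol
Product: 21 2-(Fu)cyclohexa-2,5-diene-1,4-dione
Conditions: Ag2O, MgSO4, Et2O, rt
Reagents that add atoms: none
Why: Two-electron oxidation of a hydroquinone to the p-quinone by Ag2O under neutral anhydrous conditions, which should leave the furan, the alkene and the silyl ether untouched.

**Step 10**
Reactants: 21 2-(Fu)cyclohexa-2,5-diene-1,4-dione
Product: 22 2-{4-[(R)-1-hydroxy-4-methylpent-3-en-1-yl]furan-2-yl}cyclohexa-2,5-diene-1,4-dione
Conditions: HF·pyridine (excess), THF, 0 °C → rt, polypropylene vessel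
Reagents that add atoms: none
Why: Fluoride cleavage of the Si–O bond in an acidic medium that a quinone tolerates (basic fluoride would attack it), and since the C–O bond at the stereocentre is not broken the R configuration should be kept.

**Step 11**
Reactants: 22 2-{4-[(R)-1-hydroxy-4-methylpent-3-en-1-yl]furan-2-yl}cyclohexa-2,5-diene-1,4-dione
Product: 23 (R)-1-[5-(3,6-dioxocyclohexa-1,4-dien-1-yl)furan-3-yl]-4-methylpent-3-en-1-yl 3-methylbutanoate (target)
Conditions: 3-methylbutanoic anhydride (1.5 equiv), DMAP (cat.), pyridine (2 equiv), CH2Cl2, 0 °C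
Reagents that add atoms: 3-methylbutanoic anhydride, CC(C)CC(=O)OC(=O)CC(C)C
Why: DMAP-catalysed acyl transfer to the secondary alcohol with retention (the C–O bond is untouched), run cold with only catalytic DMAP so that the quinone is exposed to as little nucleophile as possible.

**Compound list**
1 | furan-3-carbaldehyde | O=Cc1ccoc1 | starting material
2 | lithium (furan-3-yl)(morpholin-4-yl)methanolate | [Li+].[O-]C(c1ccoc1)N1CCOCC1 | intermediate
3 | lithium (5-lithiofuran-3-yl)(morpholin-4-yl)methanolate | [Li+].[O-]C(c1coc([Li])c1)N1CCOCC1 | intermediate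
4 | lithium (morpholin-4-yl)[5-(tributylstannyl)furan-3-yl]methanolate | [Li+].[O-]C(c1coc([Sn](CCCC)(CCCC)CCCC)c1)N1CCOCC1 | intermediate
5 | tributyl(4-formylfuran-2-yl)stannane | O=Cc1coc([Sn](CCCC)(CCCC)CCCC)c1 | intermediate
6 | (R)-1-[5-(tributylstannyl)furan-3-yl]but-3-en-1-yl bis(isopinocampheyl)borinate | C=CC[C@@H](OB([C@H]1C[C@H]2C[C@@H]([C@@H]1C)C2(C)C)[C@H]1C[C@H]2C[C@@H]([C@@H]1C)C2(C)C)c1coc([Sn](CCCC)(CCCC)CCCC)c1 | intermediate
7 | (R)-1-[5-(tributylstannyl)furan-3-yl]but-3-en-1-ol | C=CC[C@@H](O)c1coc([Sn](CCCC)(CCCC)CCCC)c1 | intermediate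
8 | tributyl{4-[(R)-1-(triisopropylsilyloxy)but-3-en-1-yl]furan-2-yl}stannane | C=CC[C@@H](O[Si](C(C)C)(C(C)C)C(C)C)c1coc([Sn](CCCC)(CCCC)CCCC)c1 | intermediate
9 | tributyl(Fu)stannane | CC(C)=CC[C@@H](O[Si](C(C)C)(C(C)C)C(C)C)c1coc([Sn](CCCC)(CCCC)CCCC)c1 | intermediate
10 | diisopropyl squarate (3,4-diisopropoxycyclobut-3-ene-1,2-dione) | CC(C)OC1=C(OC(C)C)C(=O)C1=O | starting material
11 | (Fu)lithium | CC(C)=CC[C@@H](O[Si](C(C)C)(C(C)C)C(C)C)c1coc([Li])c1 | intermediate
12 | 4-hydroxy-2,3-diisopropoxy-4-(Fu)cyclobut-2-en-1-one (both C4 epimers) | CC(C)=CC[C@@H](O[Si](C(C)C)(C(C)C)C(C)C)c1coc(C2(O)C(=O)C(OC(C)C)=C2OC(C)C)c1 | intermediate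
13 | 2,3-diisopropoxy-1-(Fu)cyclobut-2-ene-1,4-diol (diastereomer mixture) | CC(C)=CC[C@@H](O[Si](C(C)C)(C(C)C)C(C)C)c1coc(C2(O)C(O)C(OC(C)C)=C2OC(C)C)c1 | intermediate
14 | 4-hydroxy-2-isopropoxy-3-(Fu)cyclobut-2-en-1-one | CC(C)=CC[C@@H](O[Si](C(C)C)(C(C)C)C(C)C)c1coc(C2=C(OC(C)C)C(=O)C2O)c1 | intermediate
15 | 3-(Fu)cyclobut-3-ene-1,2-dione | CC(C)=CC[C@@H](O[Si](C(C)C)(C(C)C)C(C)C)c1coc(C2=CC(=O)C2=O)c1 | intermediate
16 | vinylmagnesium bromide | C=C[Mg]Br | starting material
17 | 4-hydroxy-3-(Fu)-4-vinylcyclobut-2-en-1-one (both C4 epimers) | CC(C)=CC[C@@H](O[Si](C(C)C)(C(C)C)C(C)C)c1coc(C2=CC(=O)C2(O)C=C)c1 | intermediate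
18 | (3Z)-4-hydroxy-3-(Fu)hexa-1,3,5-trien-1-one | CC(C)=CC[C@@H](O[Si](C(C)C)(C(C)C)C(C)C)c1coc(C(/C=C=O)=C(\O)C=C)c1 | intermediate
19 | 4-hydroxy-3-(Fu)cyclohexa-2,4-dien-1-one | CC(C)=CC[C@@H](O[Si](C(C)C)(C(C)C)C(C)C)c1coc(C2=CC(=O)CC=C2O)c1 | intermediate
20 | 2-(Fu)benzene-1,4-diol | CC(C)=CC[C@@H](O[Si](C(C)C)(C(C)C)C(C)C)c1coc(-c2cc(O)ccc2O)c1 | intermediate
21 | 2-(Fu)cyclohexa-2,5-diene-1,4-dione | CC(C)=CC[C@@H](O[Si](C(C)C)(C(C)C)C(C)C)c1coc(C2=CC(=O)C=CC2=O)c1 | intermediate
22 | 2-{4-[(R)-1-hydroxy-4-methylpent-3-en-1-yl]furan-2-yl}cyclohexa-2,5-diene-1,4-dione | CC(C)=CC[C@@H](O)c1coc(C2=CC(=O)C=CC2=O)c1 | intermediate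
23 | (R)-1-[5-(3,6-dioxocyclohexa-1,4-dien-1-yl)furan-3-yl]-4-methylpent-3-en-1-yl 3-methylbutanoate | CC(C)=CC[C@@H](OC(=O)CC(C)C)c1coc(C2=CC(=O)C=CC2=O)c1 | target

**Step count**
Total: 11 steps. Longest linear sequence: 11 steps, from furan-3-carbaldehyde 1.

**Steps most likely to fail**

Step 6. Hydride delivery to the alkoxide-bearing carbonyl of 12 may be incomplete. The double ionisation may also stall after the first hydroxyl has left, or need acid strong enough to strip the silyl ether or add HCl across the trisubstituted alkene. Fallback, setting out from 10 and 9 and returning at 15: the hydride step is moved onto the simple squarate. Diisopropyl squarate 10 is reduced with LiAlH(OtBu)3 (THF, −78 °C) to 4-hydroxy-2,3-diisopropoxycyclobut-2-en-1-one F1. F1 is silylated (TMSCl, Et3N, CH2Cl2) to 2,3-diisopropoxy-4-(trimethylsilyloxy)cyclobut-2-en-1-one F2. Furyllithium 11, made from 9 as in step 5, is added to the single carbonyl of F2 to give 2,3-diisopropoxy-1-(Fu)-4-(trimethylsilyloxy)cyclobut-2-en-1-ol F3. F3 already holds both oxygen leaving groups and should pass to 15 with a trace of HCl in CH2Cl2 at 0 °C, so the furan-bearing material never meets the aluminium hydride.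

Step 8. The ring opening may turn the hydroxyl inward so that it captures the ketene as a butenolide, or the ketene may oligomerise before the 6π closure. Fallback, setting out from 9 and returning at 20: ring B is bought instead of made. Bromohydroquinone is acetylated (Ac2O, pyridine) to 2-bromo-1,4-phenylene diacetate F4. Stille coupling of F4 with stannane 9 under a zerovalent palladium catalyst (Pd2(dba)3, AsPh3, DMF, 60 °C) should give 2-(Fu)-1,4-phenylene diacetate F5. Degassed K2CO3 in MeOH at 0 °C should remove both aryl acetates and give hydroquinone 20, which re-enters at step 9.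

Step 11. The nucleophilic catalyst or pyridine may add to the quinone, or base may degrade it, faster than acyl transfer to the hindered alcohol. Fallback, setting out from 20 and returning at 23: acylation is done before the quinone exists. HF·pyridine in THF converts 20 into 2-{4-[(R)-1-hydroxy-4-methylpent-3-en-1-yl]furan-2-yl}benzene-1,4-diol F6. 3-Methylbutanoic anhydride, pyridine and DMAP give the tris(3-methylbutanoate) F7. NH3 in MeOH at 0 °C should cleave only the two aryl esters to give (R)-1-[5-(2,5-dihydroxyphenyl)furan-3-yl]-4-methylpent-3-en-1-yl 3-methylbutanoate F8. Ag2O in Et2O then oxidises F8 to target 23.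

**Further compounds**
F1 | step 6 | 4-hydroxy-2,3-diisopropoxycyclobut-2-en-1-one | CC(C)OC1=C(OC(C)C)C(=O)C1O
F2 | step 6 | 2,3-diisopropoxy-4-(trimethylsilyloxy)cyclobut-2-en-1-one | CC(C)OC1=C(OC(C)C)C(=O)C1O[Si](C)(C)C
F3 | step 6 | 2,3-diisopropoxy-1-(Fu)-4-(trimethylsilyloxy)cyclobut-2-en-1-ol | CC(C)=CC[C@@H](O[Si](C(C)C)(C(C)C)C(C)C)c1coc(C2(O)C(O[Si](C)(C)C)C(OC(C)C)=C2OC(C)C)c1
F4 | step 8 | 2-bromo-1,4-phenylene diacetate | CC(=O)Oc1ccc(OC(C)=O)c(Br)c1
F5 | step 8 | 2-(Fu)-1,4-phenylene diacetate | CC(C)=CC[C@@H](O[Si](C(C)C)(C(C)C)C(C)C)c1coc(-c2cc(OC(C)=O)ccc2OC(C)=O)c1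
F6 | step 11 | 2-{4-[(R)-1-hydroxy-4-methylpent-3-en-1-yl]furan-2-yl}benzene-1,4-diol | CC(C)=CC[C@@H](O)c1coc(-c2cc(O)ccc2O)c1
F7 | step 11 | 2-{4-[(R)-4-methyl-1-(3-methylbutanoyloxy)pent-3-en-1-yl]furan-2-yl}-1,4-phenylene bis(3-methylbutanoate) | CC(C)=CC[C@@H](OC(=O)CC(C)C)c1coc(-c2cc(OC(=O)CC(C)C)ccc2OC(=O)CC(C)C)c1
F8 | step 11 | (R)-1-[5-(2,5-dihydroxyphenyl)furan-3-yl]-4-methylpent-3-en-1-yl 3-methylbutanoate | CC(C)=CC[C@@H](OC(=O)CC(C)C)c1coc(-c2cc(O)ccc2O)c1
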